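**Retrosynthetic overview**

- The target comes from its 4'-O-MOM ether by mild acetal exchange. Ring C of that ether is opened at O1–C2 and C4–C4a.
- This leads back to the phloroglucinol monoester of a 2-aryl-3-methoxyacrylic acid. Light moves the acyl group from O to C, then a hydroxyl adds to the methoxymethylene carbon and methanol leaves.
- Feature the strategy rests on: ring A (C4a, C5, C6, C7, C8, C8a) carries oxygen on C5, C7 and C8a, so it is phloroglucinol. In its monoester the three ring CH positions are equivalent. Acyl arrival at any of them gives the same C4–C4a ketone, flanked by two hydroxyls of which either can serve as O1 while the other becomes 5-OH.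
- The acrylic acid (ring B) comes from homovanillic acid: ortho-prenylation by dimethylpropargyl ether, semi-hydrogenation and Claisen shift, then MOM protection, formylation with methyl formate, O-methylation and saponification.
- Ring order: rings A and B are bought; ring C is the only ring formed, in step 10.

Key step: step 10

Remark: 3-chloro-3-methylbut-1-yne is taken as a commercial reagent; compound 9 is drawn as the enol tautomer, and the double-bond geometry of 9 and 14 is left undefined because it is lost in the following operation.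

**Route**

Step 1
Reactants: 1 homovanillic acid
Product: 2 methyl homovanillate (methyl 2-(4-hydroxy-3-methoxyphenyl)acetate)
Conditions: MeOH, H2SO4 (cat.), reflux
Reagents that add atoms: methanol, CO
Why: Acid-catalysed Fischer esterification in excess methanol converts only the carboxylic acid, the phenol being inert under these conditions.

Step 2
Reactants: 2 methyl homovanillate; 3 3-chloro-3-methylbut-1-yne
Product: 4 methyl 2-{3-methoxy-4-[(2-methylbut-3-yn-2-yl)oxy]phenyl}acetate
Conditions: K2CO3, KI (cat.), CuI (cat.), acetone, reflux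
Reagents that add atoms: none
Why: Copper-assisted O-alkylation of the phenoxide by the tertiary propargylic chloride is the standard entry to aryl 1,1-dimethylpropargyl ethers and leaves the methyl ester untouched.

Step 3
Reactants: 4 methyl 2-{3-methoxy-4-[(2-methylbut-3-yn-2-yl)oxy]phenyl}acetate
Product: 5 methyl 2-{3-methoxy-4-[(2-methylbut-3-en-2-yl)oxy]phenyl}acetate
Conditions: H2 (1 atm), Pd/CaCO3 poisoned with Pb(OAc)2 (Lindlar catalyst), quinoline, EtOAc, rt
Reagents that add atoms: none
Why: Lindlar semi-hydrogenation over lead-poisoned palladium stops at the terminal alkene, and the substrate holds no other reducible group.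

Step 4
Reactants: 5 methyl 2-{3-methoxy-4-[(2-methylbut-3-en-2-yl)oxy]phenyl}acetate
Product: 6 methyl 2-[4-hydroxy-3-methoxy-5-(3-methylbut-2-en-1-yl)phenyl]acetate
Conditions: PhNEt2, 180 °C, Ar
Reagents that add atoms: none
Why: Aromatic Claisen rearrangement: the [3,3] shift delivers the allyl terminus to C5, the only unsubstituted ortho carbon, with allylic inversion so that the 1,1-dimethylallyl ether becomes the prenyl group, and the blocked para position leaves no other outlet.

Step 5
Reactants: 6 methyl 2-[4-hydroxy-3-methoxy-5-(3-methylbut-2-en-1-yl)phenyl]acetate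
Product: 7 methyl 2-[3-methoxy-4-(methoxymethoxy)-5-(3-methylbut-2-en-1-yl)phenyl]acetate
Conditions: NaH (1.05 equiv), THF/DMF, 0 °C; then MOMCl, 0 °C to rt
Reagents that add atoms: chloromethyl methyl ether, COCCl
Why: Williamson-type O-alkylation of the sodium phenoxide with the reactive chloromethyl ether; the phenol is far more acidic than the arylacetate CH2, so one equivalent of NaH deprotonates only oxygen.

Step 6
Reactants: 7 methyl 2-[3-methoxy-4-(methoxymethoxy)-5-(3-methylbut-2-en-1-yl)phenyl]acetate; 8 methyl formate
Product: 9 methyl 3-hydroxy-2-[3-methoxy-4-(methoxymethoxy)-5-(3-methylbut-2-en-1-yl)phenyl]prop-2-enoate (enol of the α-formyl ester)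
Conditions: NaH, HCO2Me (excess), THF, MeOH (cat.), 0 °C to rt; then cold 1 M HCl to pH 4
Reagents that add atoms: none
Why: Crossed Claisen condensation (C-formylation): methyl formate cannot enolise and is the better electrophile, the equilibrium is pulled over by the stabilised enolate of the α-formyl ester, and the MOM acetal and prenyl group are inert to base.

Step 7
Reactants: 9 methyl 3-hydroxy-2-[3-methoxy-4-(methoxymethoxy)-5-(3-methylbut-2-en-1-yl)phenyl]prop-2-enoate
Product: 10 methyl (E)-3-methoxy-2-[3-methoxy-4-(methoxymethoxy)-5-(3-methylbut-2-en-1-yl)phenyl]prop-2-enoate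
Conditions: Me2SO4, K2CO3, DMF, rt
Reagents that add atoms: dimethyl sulfate, COS(=O)(=O)OC
Why: O-Alkylation of the ambident formyl-ester enolate by the hard electrophile dimethyl sulfate gives the β-methoxyacrylate, for which the E isomer (OMe trans to the ester) is the usual, thermodynamically preferred outcome; the geometry has no bearing on later steps.

Step 8
Reactants: 10 methyl (E)-3-methoxy-2-[3-methoxy-4-(methoxymethoxy)-5-(3-methylbut-2-en-1-yl)phenyl]prop-2-enoate
Product: 11 (E)-3-methoxy-2-[3-methoxy-4-(methoxymethoxy)-5-(3-methylbut-2-en-1-yl)phenyl]prop-2-enoic acid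
Conditions: KOH, MeOH/H2O (4:1), 60 °C; then 1 M HCl to pH 3–4, 0 °C
Reagents that add atoms: potassium hydroxide, [K+].[OH-]
Why: Saponification by acyl–oxygen cleavage, as routinely done on β-methoxyacrylate methyl esters; the MOM acetal is base-stable, and the cold, brief acidification to pH 3–4 is too mild to cleave the acetal or the enol ether.

Step 9
Reactants: 11 (E)-3-methoxy-2-[3-methoxy-4-(methoxymethoxy)-5-(3-methylbut-2-en-1-yl)phenyl]prop-2-enoic acid; 12 phloroglucinol (4 equiv)
Product: 13 3,5-dihydroxyphenyl (E)-3-methoxy-2-[3-methoxy-4-(methoxymethoxy)-5-(3-methylbut-2-en-1-yl)phenyl]prop-2-enoate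
Conditions: DIC, DMAP (cat.), THF, 0 °C to rt; aqueous washes
Reagents that add atoms: none
Why: Carbodiimide/DMAP (Steglich) esterification acylates phenol oxygen rather than ring carbon, and the fourfold excess of the symmetrical triol holds di- and tri-acylation down, the unreacted phloroglucinol being washed out with water.

Step 10
Reactants: 13 3,5-dihydroxyphenyl (E)-3-methoxy-2-[3-methoxy-4-(methoxymethoxy)-5-(3-methylbut-2-en-1-yl)phenyl]prop-2-enoate
Product: 15 5,7-dihydroxy-3-[3-methoxy-4-(methoxymethoxy)-5-(3-methylbut-2-en-1-yl)phenyl]-4H-chromen-4-one (4'-O-MOM-2'-deoxypiscerythrone), via trihydroxyphenyl methoxymethylene ketone 14 (not isolated)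
Conditions: hν (254 nm, low-pressure Hg lamp, quartz), degassed t-BuOH/MeCN (1:1), ca. 2 mM, 25 °C; then NaOAc (cat.), MeOH, 40 °C
Reagents that add atoms: none
Why: Excitation of the aryl ester homolyses the ArO–C(O) bond to a solvent-caged phenoxyl/acyl radical pair, which recombines at a ring carbon and tautomerises to the 2,4,6-trihydroxyphenyl ketone 14 (bond C4–C4a); this is the photo-Fries rearrangement, known for aryl cinnamates and 3-methylbut-2-enoates and for resorcinol monobenzoate with its free hydroxyl. Because the phenoxyl ring carries oxygen on C1, C3 and C5, recombination at C2, C4 or C6 gives one and the same ketone, so no ortho/para selectivity is required. Ring C then closes by 6-endo-trig oxa-Michael addition of a hydroxyl flanking the ketone to the methoxymethylene carbon, followed by β-elimination of methanol (bond O1–C2), the addition–elimination by which 2-hydroxyphenyl enaminones and alkoxymethylene ketones give isoflavones; the NaOAc/MeOH finish completes it. No stereocentre is formed, and light-induced E/Z scrambling of the acrylate is harmless because the attacked carbon carries only H and OMe. The step needs in-cage recombination rather than radical escape, which dilution in a degassed, fairly viscous medium favours, and chromone rather than coumarin connectivity, which is fixed because the acyl carbon is tethered to the ring oxygen before any C–C bond forms. The medium is neutral and free of Lewis acid, so the prenyl group and the MOM acetal should pass through unchanged.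

Step 11
Reactants: 15 5,7-dihydroxy-3-[3-methoxy-4-(methoxymethoxy)-5-(3-methylbut-2-en-1-yl)phenyl]-4H-chromen-4-one
Product: 16 2'-deoxypiscerythrone (5,7-dihydroxy-3-[4-hydroxy-3-methoxy-5-(3-methylbut-2-en-1-yl)phenyl]-4H-chromen-4-one)
Conditions: p-TsOH·H2O (cat.), MeOH, 40 °C
Reagents that add atoms: none
Why: Acid-catalysed acetal exchange with methanol removes the MOM group as dimethoxymethane under conditions too mild to add the freed phenol across the neighbouring prenyl double bond.

**Compound list**

1 | homovanillic acid | COc1cc(CC(=O)O)ccc1O | starting material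
2 | methyl homovanillate | COC(=O)Cc1ccc(O)c(OC)c1 | intermediate
3 | 3-chloro-3-methylbut-1-yne | CC(C)(Cl)C#C | starting material
4 | methyl 2-{3-methoxy-4-[(2-methylbut-3-yn-2-yl)oxy]phenyl}acetate | COC(=O)Cc1ccc(OC(C)(C)C#C)c(OC)c1 | intermediate
5 | methyl 2-{3-methoxy-4-[(2-methylbut-3-en-2-yl)oxy]phenyl}acetate | COC(=O)Cc1ccc(OC(C)(C)C=C)c(OC)c1 | intermediate
6 | methyl 2-[4-hydroxy-3-methoxy-5-(3-methylbut-2-en-1-yl)phenyl]acetate | COC(=O)Cc1cc(OC)c(O)c(CC=C(C)C)c1 | intermediate
7 | methyl 2-[3-methoxy-4-(methoxymethoxy)-5-(3-methylbut-2-en-1-yl)phenyl]acetate | COC(=O)Cc1cc(OC)c(OCOC)c(CC=C(C)C)c1 | intermediate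
8 | methyl formate | COC=O | starting material
9 | methyl 3-hydroxy-2-[3-methoxy-4-(methoxymethoxy)-5-(3-methylbut-2-en-1-yl)phenyl]prop-2-enoate (enol of the α-formyl ester) | COC(=O)C(=CO)c1cc(OC)c(OCOC)c(CC=C(C)C)c1 | intermediate
10 | methyl (E)-3-methoxy-2-[3-methoxy-4-(methoxymethoxy)-5-(3-methylbut-2-en-1-yl)phenyl]prop-2-enoate | CO/C=C(/C(=O)OC)c1cc(OC)c(OCOC)c(CC=C(C)C)c1 | intermediate
11 | (E)-3-methoxy-2-[3-methoxy-4-(methoxymethoxy)-5-(3-methylbut-2-en-1-yl)phenyl]prop-2-enoic acid | CO/C=C(/C(=O)O)c1cc(OC)c(OCOC)c(CC=C(C)C)c1 | intermediate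
12 | phloroglucinol | Oc1cc(O)cc(O)c1 | starting material
13 | 3,5-dihydroxyphenyl (E)-3-methoxy-2-[3-methoxy-4-(methoxymethoxy)-5-(3-methylbut-2-en-1-yl)phenyl]prop-2-enoate | CO/C=C(/C(=O)Oc1cc(O)cc(O)c1)c1cc(OC)c(OCOC)c(CC=C(C)C)c1 | intermediate
14 | 3-methoxy-2-[3-methoxy-4-(methoxymethoxy)-5-(3-methylbut-2-en-1-yl)phenyl]-1-(2,4,6-trihydroxyphenyl)prop-2-en-1-one (E/Z mixture) | COC=C(C(=O)c1c(O)cc(O)cc1O)c1cc(OC)c(OCOC)c(CC=C(C)C)c1 | intermediate
15 | 5,7-dihydroxy-3-[3-methoxy-4-(methoxymethoxy)-5-(3-methylbut-2-en-1-yl)phenyl]-4H-chromen-4-one (4'-O-MOM-2'-deoxypiscerythrone) | COCOc1c(OC)cc(-c2coc3cc(O)cc(O)c3c2=O)cc1CC=C(C)C | intermediate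
16 | 2'-deoxypiscerythrone | COc1cc(-c2coc3cc(O)cc(O)c3c2=O)cc(CC=C(C)C)c1O | target

**Step count**

Total step count: 11. Longest linear sequence: 11 steps (1 to 16); compounds 3, 8 and 12 enter as bought materials.

**Steps most likely to fail, with fallbacks**

Step 10. The radical pair may escape the solvent cage, giving phloroglucinol and reduced or decarbonylated acyl fragments. The acrylate chromophore and the accumulating chromone may also take the light, so that conversion stalls. The fallback builds ring C thermally by the deoxybenzoin/enaminone route; it sets out from 7 and 12 and comes back at 16.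
- Phloroglucinol 12 is converted into 1,3,5-tris(methoxymethoxy)benzene F1 (NaH, MOMCl, DMF).
- Ester 7 is converted into the Weinreb amide N-methoxy-N-methyl-2-[3-methoxy-4-(methoxymethoxy)-5-(3-methylbut-2-en-1-yl)phenyl]acetamide F2 (MeNHOMe·HCl, i-PrMgCl, THF, −20 °C).
- F1 is lithiated between two MOM-oxy groups (n-BuLi, THF, 0 °C) and F2 is added at −78 °C. This should give the deoxybenzoin 2-[3-methoxy-4-(methoxymethoxy)-5-(3-methylbut-2-en-1-yl)phenyl]-1-[2,4,6-tris(methoxymethoxy)phenyl]ethan-1-one F3.
- Condensation with N,N-dimethylformamide dimethyl acetal (toluene, 90 °C) should give the enaminone 3-(dimethylamino)-2-[3-methoxy-4-(methoxymethoxy)-5-(3-methylbut-2-en-1-yl)phenyl]-1-[2,4,6-tris(methoxymethoxy)phenyl]prop-2-en-1-one F4.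
- HCl in MeOH at 40 °C should then remove all four MOM groups and close ring C with loss of dimethylamine, arriving directly at 16.

Step 9. The acrylic acid is deactivated by its β-methoxy group, so acylation may be slow and rearrangement of the activated acid to an N-acylurea may compete. Over-acylation of the triol to di- and tri-esters may also consume the acid. The fallback moves the statistical differentiation onto the cheap triol; it sets out from 11 and 12 and comes back at 13.
- Phloroglucinol 12 is silylated with two equivalents of TBSCl (imidazole, DMF), and 3,5-bis(tert-butyldimethylsilyloxy)phenol F5 is separated by chromatography.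
- Its single free hydroxyl is acylated with acid 11 (DIC, DMAP, CH2Cl2) to give 3,5-bis(tert-butyldimethylsilyloxy)phenyl (E)-3-methoxy-2-[3-methoxy-4-(methoxymethoxy)-5-(3-methylbut-2-en-1-yl)phenyl]prop-2-enoate F6.
- Buffered fluoride (Et3N·3HF, THF, 0 °C) should then free the two phenols without touching the aryl ester, giving 13.

Step 4. At the temperature of the sigmatropic shift the tertiary allyl ether may fragment to phenol 2 and isoprene. The prenyl phenol may also rearrange further (abnormal Claisen pathway). The fallback installs the prenyl group by cross-coupling; it sets out from 2 and comes back at 7.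
- Iodination of the phenoxide of 2 (I2, KI, NaHCO3, aqueous MeOH) goes ortho to oxygen, the para position being blocked, and should give methyl 2-(4-hydroxy-3-iodo-5-methoxyphenyl)acetate F7.
- MOM protection (NaH, MOMCl, THF/DMF) gives methyl 2-[3-iodo-5-methoxy-4-(methoxymethoxy)phenyl]acetate F8.
- Stille coupling with tributyl(3-methylbut-2-en-1-yl)stannane (Pd(PPh3)4, DMF, 90 °C), which normally transfers the prenyl group through its unsubstituted terminus, should give 7.

**Further compounds**

F1 | step 10 | 1,3,5-tris(methoxymethoxy)benzene | COCOc1cc(OCOC)cc(OCOC)c1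
F2 | step 10 | N-methoxy-N-methyl-2-[3-methoxy-4-(methoxymethoxy)-5-(3-methylbut-2-en-1-yl)phenyl]acetamide | CON(C)C(=O)Cc1cc(OC)c(OCOC)c(CC=C(C)C)c1
F3 | step 10 | 2-[3-methoxy-4-(methoxymethoxy)-5-(3-methylbut-2-en-1-yl)phenyl]-1-[2,4,6-tris(methoxymethoxy)phenyl]ethan-1-one | COCOc1cc(OCOC)c(C(=O)Cc2cc(OC)c(OCOC)c(CC=C(C)C)c2)c(OCOC)c1
F4 | step 10 | 3-(dimethylamino)-2-[3-methoxy-4-(methoxymethoxy)-5-(3-methylbut-2-en-1-yl)phenyl]-1-[2,4,6-tris(methoxymethoxy)phenyl]prop-2-en-1-one (geometry not defined) | CN(C)C=C(C(=O)c1c(OCOC)cc(OCOC)cc1OCOC)c1cc(OC)c(OCOC)c(CC=C(C)C)c1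
F5 | step 9 | 3,5-bis(tert-butyldimethylsilyloxy)phenol | CC(C)(C)[Si](C)(C)Oc1cc(O)cc(O[Si](C)(C)C(C)(C)C)c1
F6 | step 9 | 3,5-bis(tert-butyldimethylsilyloxy)phenyl (E)-3-methoxy-2-[3-methoxy-4-(methoxymethoxy)-5-(3-methylbut-2-en-1-yl)phenyl]prop-2-enoate | CO/C=C(/C(=O)Oc1cc(O[Si](C)(C)C(C)(C)C)cc(O[Si](C)(C)C(C)(C)C)c1)c1cc(OC)c(OCOC)c(CC=C(C)C)c1
F7 | step 4 | methyl 2-(4-hydroxy-3-iodo-5-methoxyphenyl)acetate | COC(=O)Cc1cc(I)c(O)c(OC)c1
F8 | step 4 | methyl 2-[3-iodo-5-methoxy-4-(methoxymethoxy)phenyl]acetate | COC(=O)Cc1cc(I)c(OCOC)c(OC)c1
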